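**Retrosynthetic overview**

1. Target 20 ← hydroquinone 19 (oxidation) ← 4‑hydroxybenzaldehyde 17 by Dakin‑type excision of a formyl group. Quinone numbering used here: C1 = carbonyl between C2 (OMe) and C6 (side chain), C4 = the other carbonyl; the C1 oxygen replaces CHO and the C4 oxygen is the phenol of 17.
2. 17 ← one [4+2] benzannulation that makes the C5–C6 and C1–C2 bonds and the only ring. Diene 14 supplies C2(OMe)2=C3H–C4(OSiMe3)=C5H2; ynal 9 supplies C6≡C1–CHO with the complete side chain.
3. Enabling feature: the ring segment C2(OMe)=C3H–C4(=O)–C5H is a 1,3‑dioxygenated four‑carbon unit (a β‑silyloxy ketene acetal), and C1 lies para to the C4 oxygen. A formyl group on C1 therefore polarises the C6≡C1 dienophile and can later leave as formate.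
4. 9 ← (R)‑2‑undecyloxirane 4 + lithiated propiolaldehyde diethyl acetal; 4 ← (R)‑epichlorohydrin 1 + decylmagnesium bromide 2. The stereocentre comes from the chiral pool and the acetate is in place before the key step, so no protecting group is needed.
5. 14 ← 4,4‑dimethoxybut‑3‑en‑2‑one 12 ← 1,1‑dimethoxyethene 10 + acetyl chloride 11. The single carbocycle is formed once, in step 8.

Key step: step 8

Remark: the stereocentre is read as (R) (OAc > CH2–ring > undecyl > H); compounds 1, 2, 5, 10 and 11 are taken as commercial.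

**Route**

Step 1
Reactants: 1 (R)‑epichlorohydrin; 2 decylmagnesium bromide
Product: 3 (R)‑1‑chlorotridecan‑2‑ol
Conditions: CuI (5 mol %), THF, −40 → −20 °C; then H2O
Reagents that add atoms: none
Why: Copper‑catalysed opening of the terminal epoxide at its CH2 carbon (SN2) should outrun displacement of chloride at low temperature; the stereocentre of 1 is not a reacting centre and becomes C2 of 3 with unchanged (R) descriptor.

Step 2
Reactants: 3 (R)‑1‑chlorotridecan‑2‑ol
Product: 4 (R)‑2‑undecyloxirane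
Conditions: powdered NaOH, Et2O, rt
Reagents that add atoms: none
Why: Intramolecular Williamson etherification (alkoxide displaces the primary chloride); the carbinol C–O bond is kept, so the configuration is retained.

Step 3
Reactants: 4 (R)‑2‑undecyloxirane; 5 3,3‑diethoxyprop‑1‑yne
Product: 7 (R)‑1,1‑diethoxyhexadec‑2‑yn‑5‑ol, via (3,3‑diethoxyprop‑1‑yn‑1‑yl)lithium 6 (not isolated)
Conditions: 5, n‑BuLi, THF, −78 °C; BF3·OEt2, then 4, −78 °C; then H2O
Reagents that add atoms: none
Why: Yamaguchi–Hirao alkynylation, in which the BF3‑activated epoxide is opened by the lithium acetylide at the unsubstituted carbon, so the stereocentre is untouched.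

Step 4
Reactants: 7 (R)‑1,1‑diethoxyhexadec‑2‑yn‑5‑ol
Product: 8 (R)‑1,1‑diethoxyhexadec‑2‑yn‑5‑yl acetate
Conditions: Ac2O, pyridine, DMAP (cat.), CH2Cl2, 0 °C → rt
Reagents that add atoms: acetic anhydride, CC(=O)OC(C)=O
Why: DMAP‑catalysed O‑acylation of the secondary alcohol; the C–O bond at the stereocentre is not broken and the acetal is stable to base.

Step 5
Reactants: 8 (R)‑1,1‑diethoxyhexadec‑2‑yn‑5‑yl acetate
Product: 9 (R)‑1‑oxohexadec‑2‑yn‑5‑yl acetate
Conditions: HCO2H/H2O (9:1), CHCl3, 0 °C → rt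
Reagents that add atoms: water, O
Why: Acid hydrolysis of the propargylic diethyl acetal to the conjugated ynal; the secondary acetate survives and the absence of base avoids elimination of acetic acid.

Step 6
Reactants: 10 1,1‑dimethoxyethene; 11 acetyl chloride
Product: 12 4,4‑dimethoxybut‑3‑en‑2‑one
Conditions: Et3N, Et2O, −20 °C → rt; filtration
Reagents that add atoms: none
Why: C‑acylation of a nucleophilic ketene O,O‑acetal by an acid chloride, the dimethoxycarbenium intermediate being deprotonated by the amine to the push–pull enone.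

Step 7
Reactants: 12 4,4‑dimethoxybut‑3‑en‑2‑one
Product: 14 1,1‑dimethoxy‑3‑(trimethylsilyloxy)buta‑1,3‑diene, via lithium 4,4‑dimethoxybuta‑1,3‑dien‑2‑olate 13 (not isolated)
Conditions: LiN(i‑Pr)2, THF, −78 °C; then Me3SiCl, −78 → 0 °C
Reagents that add atoms: chlorotrimethylsilane, C[Si](C)(C)Cl
Why: Kinetic deprotonation of the methyl ketone and O‑silylation of the cross‑conjugated enolate, the standard preparation of 1,1‑dialkoxy‑3‑silyloxybutadienes.

Step 8
Reactants: 9 (R)‑1‑oxohexadec‑2‑yn‑5‑yl acetate; 14 1,1‑dimethoxy‑3‑(trimethylsilyloxy)buta‑1,3‑diene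
Product: 17 (R)‑1‑(2‑formyl‑5‑hydroxy‑3‑methoxyphenyl)tridecan‑2‑yl acetate, via cyclohexa‑1,4‑diene cycloadduct 15 (not isolated), via aryl trimethylsilyl ether 16 (not isolated)
Conditions: 14 (1.5 equiv), toluene, rt → 60 °C; then 0.5 M aq. HCl, THF, rt
Reagents that add atoms: none
Why: Thermal normal‑electron‑demand Diels–Alder reaction of the doubly donor‑substituted diene 14 with the acceptor alkyne of 9; the closest known reaction type is the benzannulation of 1,1‑dialkoxy‑3‑silyloxybutadienes with acetylenic aldehydes, ketones and esters to resorcinol monoethers. The six‑membered carbocycle closes by an intermolecular, concerted but asynchronous [4+2] cycloaddition: the CH2 terminus of the diene bonds to the alkyne β‑carbon (future C6, carrying the side chain) and the ketene acetal carbon (future C2) bonds to the formyl‑bearing α‑carbon (future C1). Cycloadduct 15 should aromatise by 1,4‑elimination of methanol from its ketal carbon, and dilute acid then cleaves silyl ether 16 to the phenol. No new stereocentre is formed, and the acetoxy stereocentre is not acidic and is untouched by neutral heating. The step needs regioselectivity, secured by the match of the largest HOMO coefficient (CH2 terminus, reinforced by both the silyloxy and the two methoxy donors) with the largest LUMO coefficient (β‑carbon of the ynal). It also needs chemoselectivity for C≡C over C=O, secured by working without a Lewis acid so that hetero‑Diels–Alder and aldol‑type additions to the formyl group stay slow.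

Step 9
Reactants: 17 (R)‑1‑(2‑formyl‑5‑hydroxy‑3‑methoxyphenyl)tridecan‑2‑yl acetate
Product: 19 (R)‑1‑(2,5‑dihydroxy‑3‑methoxyphenyl)tridecan‑2‑yl acetate, via aryl formate 18 (not isolated)
Conditions: mCPBA, CH2Cl2, 0 °C → rt; aq. Na2S2O3/NaHCO3 wash; then Et3N (cat.), MeOH, 0 °C, argon
Reagents that add atoms: 3‑chloroperoxybenzoic acid, OOC(=O)c1cccc(Cl)c1
Why: Dakin‑type Baeyer–Villiger oxidation in which the electron‑rich aryl group (para hydroxyl, ortho methoxy) migrates to oxygen to give formate 18; amine‑catalysed methanolysis then cleaves the aryl formate far faster than the secondary alkyl acetate.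

Step 10
Reactants: 19 (R)‑1‑(2,5‑dihydroxy‑3‑methoxyphenyl)tridecan‑2‑yl acetate
Product: 20 (R)‑1‑(5‑methoxy‑3,6‑dioxocyclohexa‑1,4‑dien‑1‑yl)tridecan‑2‑yl acetate
Conditions: Ag2O, Na2SO4, Et2O, rt
Reagents that add atoms: none
Why: Two‑electron oxidation of a hydroquinone to the 1,4‑benzoquinone under neutral, anhydrous conditions that leave the acetate and the remote stereocentre untouched.

**Compound list**

1 | (R)‑epichlorohydrin [(R)‑2‑(chloromethyl)oxirane] | ClC[C@H]1CO1 | starting material
2 | decylmagnesium bromide | CCCCCCCCCC[Mg]Br | starting material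
3 | (R)‑1‑chlorotridecan‑2‑ol | CCCCCCCCCCC[C@@H](O)CCl | intermediate
4 | (R)‑2‑undecyloxirane | CCCCCCCCCCC[C@@H]1CO1 | intermediate
5 | 3,3‑diethoxyprop‑1‑yne | C#CC(OCC)OCC | starting material
6 | (3,3‑diethoxyprop‑1‑yn‑1‑yl)lithium | [Li]C#CC(OCC)OCC | intermediate (not isolated)
7 | (R)‑1,1‑diethoxyhexadec‑2‑yn‑5‑ol | CCCCCCCCCCC[C@@H](O)CC#CC(OCC)OCC | intermediate
8 | (R)‑1,1‑diethoxyhexadec‑2‑yn‑5‑yl acetate | CCCCCCCCCCC[C@@H](OC(C)=O)CC#CC(OCC)OCC | intermediate
9 | (R)‑1‑oxohexadec‑2‑yn‑5‑yl acetate | CCCCCCCCCCC[C@@H](OC(C)=O)CC#CC=O | intermediate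
10 | 1,1‑dimethoxyethene | C=C(OC)OC | starting material
11 | acetyl chloride | CC(Cl)=O | starting material
12 | 4,4‑dimethoxybut‑3‑en‑2‑one | CC(=O)C=C(OC)OC | intermediate
13 | lithium 4,4‑dimethoxybuta‑1,3‑dien‑2‑olate | [Li]OC(=C)C=C(OC)OC | intermediate (not isolated)
14 | 1,1‑dimethoxy‑3‑(trimethylsilyloxy)buta‑1,3‑diene | C=C(O[Si](C)(C)C)C=C(OC)OC | intermediate
15 | (R)‑1‑[2‑formyl‑3,3‑dimethoxy‑5‑(trimethylsilyloxy)cyclohexa‑1,4‑dien‑1‑yl]tridecan‑2‑yl acetate | CCCCCCCCCCC[C@@H](OC(C)=O)CC1=C(C=O)C(OC)(OC)C=C(O[Si](C)(C)C)C1 | intermediate (not isolated)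
16 | (R)‑1‑[2‑formyl‑3‑methoxy‑5‑(trimethylsilyloxy)phenyl]tridecan‑2‑yl acetate | CCCCCCCCCCC[C@@H](OC(C)=O)Cc1cc(O[Si](C)(C)C)cc(OC)c1C=O | intermediate (not isolated)
17 | (R)‑1‑(2‑formyl‑5‑hydroxy‑3‑methoxyphenyl)tridecan‑2‑yl acetate | CCCCCCCCCCC[C@@H](OC(C)=O)Cc1cc(O)cc(OC)c1C=O | intermediate
18 | (R)‑1‑[2‑(formyloxy)‑5‑hydroxy‑3‑methoxyphenyl]tridecan‑2‑yl acetate | CCCCCCCCCCC[C@@H](OC(C)=O)Cc1cc(O)cc(OC)c1OC=O | intermediate (not isolated)
19 | (R)‑1‑(2,5‑dihydroxy‑3‑methoxyphenyl)tridecan‑2‑yl acetate | CCCCCCCCCCC[C@@H](OC(C)=O)Cc1cc(O)cc(OC)c1O | intermediate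
20 | (R)‑1‑(5‑methoxy‑3,6‑dioxocyclohexa‑1,4‑dien‑1‑yl)tridecan‑2‑yl acetate | CCCCCCCCCCC[C@H](CC1=CC(=O)C=C(OC)C1=O)OC(C)=O | target

**Step count**

Total steps: 10. Longest linear sequence: 8 (steps 1–5, 8, 9, 10).

**Steps most likely to fail**

1. Step 8. The diene may attack the formyl group (hetero‑Diels–Alder or silyl‑transfer aldol addition) instead of the alkyne, or may decompose thermally before a slow cycloaddition at the β‑alkylated alkyne. The fallback buys the ring instead of building it; it sets out from 4 and comes back to the route at 20. CuI‑catalysed opening of 4 with 3,5‑dimethoxyphenylmagnesium bromide (THF, −20 °C) should give (R)‑1‑(3,5‑dimethoxyphenyl)tridecan‑2‑ol F1. Acetylation (Ac2O, pyridine, DMAP) should give (R)‑1‑(3,5‑dimethoxyphenyl)tridecan‑2‑yl acetate F2. Vilsmeier–Haack formylation (POCl3, DMF, then aq. NaOAc), directed ortho to the side chain and para to a methoxy group, should give (R)‑1‑(2‑formyl‑3,5‑dimethoxyphenyl)tridecan‑2‑yl acetate F3. Baeyer–Villiger oxidation (mCPBA, CH2Cl2) should give (R)‑1‑[2‑(formyloxy)‑3,5‑dimethoxyphenyl]tridecan‑2‑yl acetate F4, which Et3N‑catalysed methanolysis converts to (R)‑1‑(2‑hydroxy‑3,5‑dimethoxyphenyl)tridecan‑2‑yl acetate F5. Oxidative demethylation of this para‑methoxyphenol with (NH4)2Ce(NO3)6 in MeCN/H2O at 0 °C should give 20.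

2. Step 9. Peracid oxidation of the free, electron‑rich phenol ring may compete with formyl‑to‑formate migration at the doubly ortho‑substituted aldehyde, and the secondary acetate may be partly lost during formate cleavage. The fallback removes the formyl carbon as CO and brings in the C1 oxygen afterwards; it sets out from 17 and comes back at 20. Tsuji–Wilkinson decarbonylation with stoichiometric RhCl(PPh3)3 (toluene, 110 °C) should give (R)‑1‑(3‑hydroxy‑5‑methoxyphenyl)tridecan‑2‑yl acetate F6. Teuber oxidation with (KSO3)2NO (KH2PO4 buffer, acetone/H2O, rt) para to the hydroxyl, between the methoxy‑ and alkyl‑bearing carbons, should then give 20.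

3. Step 6. O‑demethylation of the acylated dimethoxycarbenium ion (leading to the β‑keto ester) and ketene formation from acetyl chloride and the amine may compete with C‑acylation. The fallback makes the enone by substitution at a dichlorovinyl ketone; it sets out from 11 and comes back at 12. AlCl3‑mediated acylation of 1,1‑dichloroethene with 11 (CH2Cl2, 0 °C) should give 4,4,4‑trichlorobutan‑2‑one F7, which loses HCl on distillation to give 4,4‑dichlorobut‑3‑en‑2‑one F8. Double addition–elimination with NaOMe (2 equiv, MeOH, 0 °C) should give 12.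

**Further compounds**

F1 | step 8 | (R)‑1‑(3,5‑dimethoxyphenyl)tridecan‑2‑ol | CCCCCCCCCCC[C@@H](O)Cc1cc(OC)cc(OC)c1
F2 | step 8 | (R)‑1‑(3,5‑dimethoxyphenyl)tridecan‑2‑yl acetate | CCCCCCCCCCC[C@@H](OC(C)=O)Cc1cc(OC)cc(OC)c1
F3 | step 8 | (R)‑1‑(2‑formyl‑3,5‑dimethoxyphenyl)tridecan‑2‑yl acetate | CCCCCCCCCCC[C@@H](OC(C)=O)Cc1cc(OC)cc(OC)c1C=O
F4 | step 8 | (R)‑1‑[2‑(formyloxy)‑3,5‑dimethoxyphenyl]tridecan‑2‑yl acetate | CCCCCCCCCCC[C@@H](OC(C)=O)Cc1cc(OC)cc(OC)c1OC=O
F5 | step 8 | (R)‑1‑(2‑hydroxy‑3,5‑dimethoxyphenyl)tridecan‑2‑yl acetate | CCCCCCCCCCC[C@@H](OC(C)=O)Cc1cc(OC)cc(OC)c1O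
F6 | step 9 | (R)‑1‑(3‑hydroxy‑5‑methoxyphenyl)tridecan‑2‑yl acetate | CCCCCCCCCCC[C@@H](OC(C)=O)Cc1cc(O)cc(OC)c1
F7 | step 6 | 4,4,4‑trichlorobutan‑2‑one | CC(=O)CC(Cl)(Cl)Cl
F8 | step 6 | 4,4‑dichlorobut‑3‑en‑2‑one | CC(=O)C=C(Cl)Cl
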